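The readings are simulated for an exercise; scatter was added.

Two questions are asked of this flask, and both concern how the rate at one fixed fraction converted follows the charge of free catalyst.

| flask | starting material | free catalyst | remark |
|---|---|---|---|
| summer | 0.25 M | 0.50 mM | run made earlier |
| dusk | 1 M | 0.50 mM | run made earlier |
| spring | 0.50 M | 0.75 mM | run made earlier |
| flask | 0.50 M | 0.50 mM |  |

| run | time / min | product / % | starting material / % |
|---|---|---|---|
| summer | 4.00 | 33.9 | 65.7 |
| summer | 12.0 | 66.9 | 33.3 |
| summer | 20.0 | 80.2 | 19.7 |
| summer | 30.0 | 88.8 | 10.9 |
| summer | 50.0 | 95.0 | 5.1 |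
| summer | 60.0 | 96.9 | 3.5 |
| dusk | 10.0 | 61.9 | 39.1 |
| dusk | 20.0 | 80.5 | 19.2 |
| dusk | 30.0 | 89.2 | 11.2 |
| dusk | 40.0 | 92.9 | 7.4 |
| dusk | 50.0 | 94.4 | 5.0 |
| dusk | 60.0 | 96.9 | 3.6 |
| spring | 5.00 | 52.5 | 47.4 |
| spring | 10.0 | 73.4 | 26.9 |
| spring | 15.0 | 83.5 | 16.3 |
| spring | 30.0 | 94.1 | 6.3 |
| spring | 60.0 | 97.8 | 1.6 |

(readings scatter by 0.3 percentage points)

- factor on the rate of making product when 30% of the starting material are converted if free catalyst is charged twice over
- factor on the rate when 30% of the starting material are converted if free catalyst is charged at 0.050 mM instead

- the numbers in the tables scatter by 0.3 percentage points (one standard deviation)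

Call the fraction of starting material left S and plot L = ln(1/S). The summer run leaves 19.7% at 20.0 min and the dusk run leaves 19.2% at 20.0 min, although the dusk charge of starting material is 4.00 times the summer one, so treat the decay as pseudo-first-order, with the slope of L as a measure of the working catalyst. In the summer run that slope falls from 0.105 min⁻¹ at the start to 0.0379 min⁻¹ late on. Define the reach as the gain in L over which the slope falls by a factor e, and take it between the midpoints of those windows: 2.52. The spring run, with 1.50 times the catalyst, starts at 0.149 min⁻¹ and reads 2.60, so at 30% conversion the slope keeps 86.8% of its start value by the summer reach and 87.2% by the spring reach.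

Now go two ways. First compare the start slopes: spring's first window stands at a raw ratio of 1.42 to summer's, but that window covers more L. Put the reach back in to carry each slope to L = 0, and the ratio becomes 1.51. Second, compare times: interpolated, summer reaches spring's 26.9% at 15.3 min, which is 1.53 times spring's 10.0 min. Both follow the charge ratio, so my order in catalyst is 1.02, giving about 2.03 and 0.0962. The lower charge is an extrapolation.

The forecast says 2 and 0.1: “The rate therefore scales linearly with charge.”

The flask gives 2.00 and 0.100.

    starting material + free catalyst → free catalyst + product (k = 3.80 L mol⁻¹ s⁻¹)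
    2 free catalyst → spent catalyst (k = 0.720 L mol⁻¹ s⁻¹)

With twice the charge, the 3.35 min to that conversion becomes half as long. Apply the reach to this flask at 25.0 min: with 14.5% of the starting material left, it puts the slope at 46.5% of its start value, and free catalyst then stands at 48.1% of its charge.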